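**Retrosynthetic overview**
1. Feature: the flavanone pyranone ring C (O1–C2–C3–C4) is tied to phloroglucinol ring A at both ends, through O1–C8a and C4–C4a. C2 and C3, with the 4-oxygenated ring B, can therefore arrive together as a styrene.
2. Endgame: target ⇐ heptabenzyl (2R)-flavanone (hydrogenolysis) ⇐ (2R,4R)-cis-4-methoxyflavan (oxidative cleavage of the C4 methyl ether to C4=O).
3. Key disconnection: C3–C4 and O1–C2 are cut together (retro-[4+2]). This gives 4-(benzyloxy)styrene and a 5-aryl-4,6-bis(benzyloxy)salicylaldehyde, used as its 4-methoxy ortho-quinone methide.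
4. Salicylaldehyde ⇐ ortho-formylation of a locally symmetric 4-aryl-3,5-bis(benzyloxy)phenol ⇐ Suzuki–Miyaura union (ring A C6 to the catechol ring of the flavone) of a flavone boronate with a 2,6-bis(benzyloxy)aryl triflate. The triflate position is fixed by para-oxidation of 3,5-bis(benzyloxy)phenol.
5. Order of ring formation: flavone pyranone ring first (Claisen–Schmidt, I2/DMSO), then the biaryl bond, flavanone ring C last.

Key step: step 13

Assumption: the target SMILES fixes only C2 (R) and no axial descriptor, so from the salicylaldehyde stage on the tri-ortho-substituted biaryl axis is carried as an unassigned rotamer or atropisomer mixture expected to equilibrate once the flanking benzyl ethers are gone, and the catalyst antipode used in the key step is the one that delivers 2R.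

**Step 1**
Reactants: 1 3,5-bis(benzyloxy)phenol
Product: 2 2,6-bis(benzyloxy)-1,4-benzoquinone
Conditions: K2[ON(SO3)2] (2.5 equiv), KH2PO4 buffer, acetone/H2O, rt
Reagents that add atoms: dipotassium nitrosodisulfonate, [K+].[K+].[O]N(S(=O)(=O)[O-])S(=O)(=O)[O-]
Why: Teuber oxidation of a para-unsubstituted phenol gives the p-quinone, which places an oxygen handle on the carbon between the two benzyloxy groups, a site that direct halogenation of 1 (ortho and para positions of similar reactivity) would not select cleanly.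

**Step 2**
Reactants: 2 2,6-bis(benzyloxy)-1,4-benzoquinone
Product: 3 2,6-bis(benzyloxy)benzene-1,4-diol
Conditions: Na2S2O4, THF/H2O, rt, under Ar
Reagents that add atoms: none
Why: Dithionite reduction of a quinone to its hydroquinone is mild and leaves benzyl ethers untouched.

**Step 3**
Reactants: 3 2,6-bis(benzyloxy)benzene-1,4-diol
Product: 4 2,6-bis(benzyloxy)-4-(triisopropylsilyloxy)phenol
Conditions: TIPSCl (1.05 equiv), imidazole, DMF, 0 °C
Reagents that add atoms: triisopropylsilyl chloride, CC(C)[Si](Cl)(C(C)C)C(C)C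
Why: Sterically controlled monosilylation, because the bulky chloride reacts at the hydroxyl flanked by two hydrogens and not at the one buried between, and hydrogen-bonded to, the two benzyloxy groups.

**Step 4**
Reactants: 4 2,6-bis(benzyloxy)-4-(triisopropylsilyloxy)phenol
Product: 5 2,6-bis(benzyloxy)-4-(triisopropylsilyloxy)phenyl trifluoromethanesulfonate
Conditions: Tf2O, pyridine, CH2Cl2, 0 °C
Reagents that add atoms: trifluoromethanesulfonic anhydride, O=S(=O)(OS(=O)(=O)C(F)(F)F)C(F)(F)F
Why: O-Triflation works on 2,6-dialkoxyphenols because the sulfonyl electrophile is small, and silyl and benzyl ethers tolerate pyridine-buffered Tf2O.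

**Step 5**
Reactants: 6 3,4-bis(benzyloxy)benzaldehyde
Product: 7 2-bromo-4,5-bis(benzyloxy)benzaldehyde
Conditions: Br2, NaOAc, AcOH, rt
Reagents that add atoms: bromine, BrBr
Why: Electrophilic aromatic bromination goes para to the 3-benzyloxy group and ortho to the aldehyde, as for 3,4-dialkoxybenzaldehydes in general, while NaOAc takes up HBr so the benzyl ethers stay on.

**Step 6**
Reactants: 8 2',4',6'-trihydroxyacetophenone
Product: 9 2'-hydroxy-4',6'-bis(benzyloxy)acetophenone
Conditions: BnBr (2.1 equiv), K2CO3, DMF, rt to 50 °C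
Reagents that add atoms: benzyl bromide, BrCc1ccccc1
Why: Williamson etherification stops after two benzylations because the last hydroxyl is chelated to the acetyl carbonyl and is far less nucleophilic.

**Step 7**
Reactants: 7 2-bromo-4,5-bis(benzyloxy)benzaldehyde; 9 2'-hydroxy-4',6'-bis(benzyloxy)acetophenone
Product: 10 (E)-1-[2-hydroxy-4,6-bis(benzyloxy)phenyl]-3-[2-bromo-4,5-bis(benzyloxy)phenyl]prop-2-en-1-one
Conditions: KOH, EtOH/THF, rt
Reagents that add atoms: none
Why: Claisen–Schmidt condensation of a non-enolisable aldehyde with the methyl ketone gives the conjugated (E)-chalcone under thermodynamic control.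

**Step 8**
Reactants: 10 (E)-2'-hydroxychalcone
Product: 11 5,7-bis(benzyloxy)-2-[2-bromo-4,5-bis(benzyloxy)phenyl]-4H-chromen-4-one
Conditions: I2 (10 mol %), DMSO, 130 °C
Reagents that add atoms: none
Why: Iodine-catalysed oxidative cyclisation of a 2'-hydroxychalcone (oxa-Michael closure, then dehydrogenation) forms the flavone pyranone ring with DMSO as terminal oxidant, and the low iodine loading limits ring iodination.

**Step 9**
Reactants: 11 2'-bromoflavone
Product: 12 5,7-bis(benzyloxy)-2-[4,5-bis(benzyloxy)-2-(4,4,5,5-tetramethyl-1,3,2-dioxaborolan-2-yl)phenyl]-4H-chromen-4-one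
Conditions: B2pin2, PdCl2(dppf) (5 mol %), KOAc, 1,4-dioxane, 90 °C
Reagents that add atoms: bis(pinacolato)diboron, CC1(C)OB(OC1(C)C)B1OC(C)(C)C(C)(C)O1
Why: Miyaura borylation of an aryl bromide tolerates the chromone and benzyl ethers, and the weak base KOAc prevents homocoupling.

**Step 10**
Reactants: 5 aryl triflate; 12 flavone pinacol boronate
Product: 13 5,7-bis(benzyloxy)-2-{4,5-bis(benzyloxy)-2-[2,6-bis(benzyloxy)-4-(triisopropylsilyloxy)phenyl]phenyl}-4H-chromen-4-one
Conditions: Pd(OAc)2 (5 mol %), SPhos (10 mol %), K3PO4, toluene/H2O, 100 °C, degassed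
Reagents that add atoms: none
Why: Suzuki–Miyaura coupling with a bulky electron-rich biaryl monophosphine is the standard route to tri-ortho-substituted biaryls, the triflate is the only carbon–leaving-group bond present, and any TIPS loss only anticipates step 11.

**Step 11**
Reactants: 13 TIPS-protected biaryl flavone
Product: 14 5,7-bis(benzyloxy)-2-{4,5-bis(benzyloxy)-2-[2,6-bis(benzyloxy)-4-hydroxyphenyl]phenyl}-4H-chromen-4-one
Conditions: Bu4NF, AcOH, THF, 0 °C
Reagents that add atoms: none
Why: Fluoride cleaves the aryl silyl ether selectively, and the acetic acid buffer protects the base-sensitive chromone.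

**Step 12**
Reactants: 14 flavone-bearing 4-aryl-3,5-bis(benzyloxy)phenol
Product: 15 2-hydroxy-4,6-bis(benzyloxy)-5-{4,5-bis(benzyloxy)-2-[5,7-bis(benzyloxy)-4-oxo-4H-chromen-2-yl]phenyl}benzaldehyde
Conditions: MgCl2, Et3N, (CH2O)n, THF, reflux; then 1 M HCl
Reagents that add atoms: paraformaldehyde (as formaldehyde), C=O
Why: In the Casnati–Skattebøl formylation the magnesium phenoxide delivers formaldehyde only ortho to the free hydroxyl, and since the two ortho positions of ring A are constitutionally equivalent, a single regioisomer results with the aryl group para to the hydroxyl.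

**Step 13**
Reactants: 15 5-aryl-4,6-bis(benzyloxy)salicylaldehyde; 16 4-(benzyloxy)styrene
Product: 19 (2R,4R)-2,4-cis-5,7-bis(benzyloxy)-2-[4-(benzyloxy)phenyl]-4-methoxychroman bearing at C6 the 4,5-bis(benzyloxy)-2-[5,7-bis(benzyloxy)-4-oxo-4H-chromen-2-yl]phenyl group, via dimethyl acetal 17 (not isolated), via O-methyl oxocarbenium ion 18 (not isolated)
Conditions: HC(OMe)3 (2 equiv), BINOL-derived chiral imidodiphosphoric acid with 3,3'-aryl groups (10 mol %), 5 Å MS, toluene/CH2Cl2, −20 °C; 16 (3 equiv) added slowly; Et3N quench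
Reagents that add atoms: trimethyl orthoformate, COC(OC)OC
Why: Proposed new method: trimethyl orthoformate turns the chelated aldehyde of 15 into acetal 17, the chiral acid expels methanol from it to give the (E)-O-methyl oxocarbenium ion 18 (the O-protonated 4-methoxy ortho-quinone methide) as a hydrogen-bonded contact ion pair with the imidodiphosphate, and the CH2 terminus of 16 bonds to C4 while its benzylic carbon bonds to O1. The closest known reaction types are the racemic Lewis- or Brønsted-acid three-component union of salicylaldehydes, orthoformates and styrenes to 2,4-cis-4-alkoxyflavans and the enantioselective but intramolecular ortho-quinone methide [4+2] under imidodiphosphoric acids, whereas the intermolecular enantioselective version is without precedent. Ring C is closed as a six-membered oxygen heterocycle in an inverse-electron-demand hetero-[4+2] mode that is concerted but strongly asynchronous, its stepwise limit being Prins addition at C4 followed by capture of the C2 benzylic cation by the phenolic O1. C2 (R) is set by catalyst control, the anion shielding one face of the ion pair, and C4 (R) is set relative to C2 by the endo transition state that places the 2-aryl and 4-methoxy groups cis and both pseudo-equatorial, this second centre being erased in step 14. Regioselectivity (benzylic carbon to oxygen) follows from the polarisation of 16 by its 4-benzyloxy group, and the 6-aryl constitution is secured because the only free hydroxyl of ring A is the one para to the biaryl bond. The three oxygens of ring A let 17 ionise under a moderately strong acid, which should spare the benzyl ethers and the electron-poor flavone enone and hold back cationic oligomerisation of slowly added 16.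

**Step 14**
Reactants: 19 (2R,4R)-cis-4-methoxyflavan
Product: 20 (2R)-5,7-bis(benzyloxy)-2-[4-(benzyloxy)phenyl]-6-{4,5-bis(benzyloxy)-2-[5,7-bis(benzyloxy)-4-oxo-4H-chromen-2-yl]phenyl}chroman-4-one
Conditions: DDQ (1.5 equiv), CH2Cl2/pH 7 phosphate buffer, 0 °C to rt
Reagents that add atoms: water, O
Why: This is the oxidative cleavage of an electron-rich benzylic ether known from p-methoxybenzyl ethers, in which DDQ removes the pseudo-axial C4 hydride aligned with the trialkoxy ring A, water adds to the oxocarbenium ion and methanol leaves to give the ketone, while C2 is not touched under buffered conditions.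

**Step 15**
Reactants: 20 heptabenzyl (2R)-flavanone
Product: 21 (2R)-5,7-dihydroxy-2-(4-hydroxyphenyl)-6-[2-(5,7-dihydroxy-4-oxo-4H-chromen-2-yl)-4,5-dihydroxyphenyl]chroman-4-one (target)
Conditions: H2 (1 atm), 10% Pd/C, THF/MeOH, rt, stopped at full debenzylation
Reagents that add atoms: none
Why: Neutral catalytic hydrogenolysis removes all seven aryl benzyl ethers much faster than it reduces the flavone C2=C3 bond or the chelated ketone, and the absence of base keeps C2 from racemising through ring opening to the chalcone.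

**Compound list**
1 | 3,5-bis(benzyloxy)phenol | Oc1cc(OCc2ccccc2)cc(OCc2ccccc2)c1 | starting material
2 | 2,6-bis(benzyloxy)-1,4-benzoquinone | O=C1C=C(OCc2ccccc2)C(=O)C(OCc2ccccc2)=C1 | intermediate
3 | 2,6-bis(benzyloxy)benzene-1,4-diol | Oc1cc(OCc2ccccc2)c(O)c(OCc2ccccc2)c1 | intermediate
4 | 2,6-bis(benzyloxy)-4-(triisopropylsilyloxy)phenol | CC(C)[Si](Oc1cc(OCc2ccccc2)c(O)c(OCc2ccccc2)c1)(C(C)C)C(C)C | intermediate
5 | 2,6-bis(benzyloxy)-4-(triisopropylsilyloxy)phenyl trifluoromethanesulfonate | CC(C)[Si](Oc1cc(OCc2ccccc2)c(OS(=O)(=O)C(F)(F)F)c(OCc2ccccc2)c1)(C(C)C)C(C)C | intermediate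
6 | 3,4-bis(benzyloxy)benzaldehyde | O=Cc1ccc(OCc2ccccc2)c(OCc2ccccc2)c1 | starting material
7 | 2-bromo-4,5-bis(benzyloxy)benzaldehyde | O=Cc1cc(OCc2ccccc2)c(OCc2ccccc2)cc1Br | intermediate
8 | 2',4',6'-trihydroxyacetophenone | CC(=O)c1c(O)cc(O)cc1O | starting material
9 | 2'-hydroxy-4',6'-bis(benzyloxy)acetophenone | CC(=O)c1c(O)cc(OCc2ccccc2)cc1OCc1ccccc1 | intermediate
10 | (E)-1-[2-hydroxy-4,6-bis(benzyloxy)phenyl]-3-[2-bromo-4,5-bis(benzyloxy)phenyl]prop-2-en-1-one | O=C(/C=C/c1cc(OCc2ccccc2)c(OCc2ccccc2)cc1Br)c1c(O)cc(OCc2ccccc2)cc1OCc1ccccc1 | intermediate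
11 | 5,7-bis(benzyloxy)-2-[2-bromo-4,5-bis(benzyloxy)phenyl]-4H-chromen-4-one | O=c1cc(-c2cc(OCc3ccccc3)c(OCc3ccccc3)cc2Br)oc2cc(OCc3ccccc3)cc(OCc3ccccc3)c12 | intermediate
12 | pinacol boronate of 11 (boron in place of bromine) | O=c1cc(-c2cc(OCc3ccccc3)c(OCc3ccccc3)cc2B2OC(C)(C)C(C)(C)O2)oc2cc(OCc3ccccc3)cc(OCc3ccccc3)c12 | intermediate
13 | TIPS-protected flavone-bearing 4-aryl-3,5-bis(benzyloxy)phenol | CC(C)[Si](Oc1cc(OCc2ccccc2)c(-c2cc(OCc3ccccc3)c(OCc3ccccc3)cc2-c2cc(=O)c3c(OCc4ccccc4)cc(OCc4ccccc4)cc3o2)c(OCc2ccccc2)c1)(C(C)C)C(C)C | intermediate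
14 | flavone-bearing 4-aryl-3,5-bis(benzyloxy)phenol | Oc1cc(OCc2ccccc2)c(-c2cc(OCc3ccccc3)c(OCc3ccccc3)cc2-c2cc(=O)c3c(OCc4ccccc4)cc(OCc4ccccc4)cc3o2)c(OCc2ccccc2)c1 | intermediate
15 | 2-hydroxy-4,6-bis(benzyloxy)-5-arylbenzaldehyde carrying the perbenzylated flavone | O=Cc1c(O)cc(OCc2ccccc2)c(-c2cc(OCc3ccccc3)c(OCc3ccccc3)cc2-c2cc(=O)c3c(OCc4ccccc4)cc(OCc4ccccc4)cc3o2)c1OCc1ccccc1 | intermediate
16 | 4-(benzyloxy)styrene | C=Cc1ccc(OCc2ccccc2)cc1 | starting material
17 | dimethyl acetal of 15 | COC(OC)c1c(O)cc(OCc2ccccc2)c(-c2cc(OCc3ccccc3)c(OCc3ccccc3)cc2-c2cc(=O)c3c(OCc4ccccc4)cc(OCc4ccccc4)cc3o2)c1OCc1ccccc1 | intermediate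
18 | (E)-O-methyl oxocarbenium ion of 15 (protonated 4-methoxy ortho-quinone methide, imidodiphosphate counterion) | C/[O+]=C/c1c(O)cc(OCc2ccccc2)c(-c2cc(OCc3ccccc3)c(OCc3ccccc3)cc2-c2cc(=O)c3c(OCc4ccccc4)cc(OCc4ccccc4)cc3o2)c1OCc1ccccc1 | intermediate
19 | (2R,4R)-2,4-cis-4-methoxyflavan carrying the perbenzylated flavone at C6 | CO[C@@H]1C[C@H](c2ccc(OCc3ccccc3)cc2)Oc2cc(OCc3ccccc3)c(-c3cc(OCc4ccccc4)c(OCc4ccccc4)cc3-c3cc(=O)c4c(OCc5ccccc5)cc(OCc5ccccc5)cc4o3)c(OCc3ccccc3)c21 | intermediate
20 | (2R)-flavanone heptabenzyl ether | O=C1C[C@H](c2ccc(OCc3ccccc3)cc2)Oc2cc(OCc3ccccc3)c(-c3cc(OCc4ccccc4)c(OCc4ccccc4)cc3-c3cc(=O)c4c(OCc5ccccc5)cc(OCc5ccccc5)cc4o3)c(OCc3ccccc3)c21 | intermediate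
21 | (2R)-5,7-dihydroxy-2-(4-hydroxyphenyl)-6-[2-(5,7-dihydroxy-4-oxo-4H-chromen-2-yl)-4,5-dihydroxyphenyl]chroman-4-one | O=C1C[C@H](c2ccc(O)cc2)Oc2cc(O)c(-c3cc(O)c(O)cc3-c3cc(=O)c4c(O)cc(O)cc4o3)c(O)c21 | target

**Total step count:** 15. **Longest linear sequence:** 10 steps. This is steps 5, 7, 8, 9, 10, 11, 12, 13, 14, 15, and the branch through steps 1–4 is equally long.

**Steps most likely to fail**

**Step 13 (key step).**
- Facial discrimination may be poor because the very large 5-aryl substituent may not fit a confined chiral pocket.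
- The basic pyranone carbonyl of the flavone may bind the acid.
- The styrene may oligomerise cationically.
- Acid-induced re-ionisation of the C2–O1 bond may erode the enantiomeric purity.
- Fallback, which uses known chemistry and no quinone methide, sets out from 15:
  - Chemoselective methyl addition to the aldehyde with MeTi(OiPr)3 should give the racemic 1-arylethanol F1.
  - MnO2 oxidation should give the 2-hydroxyacetophenone F2.
  - Condensation with N,N-dimethylformamide dimethyl acetal should give the enaminone F3.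
  - Acid-induced ring closure should give the 6-aryl-5,7-bis(benzyloxy)chromone F4.
  - A Hayashi–Miyaura 1,4-addition of 4-(benzyloxy)phenylboronic acid then sets C2 (R). It uses [Rh(OH)(cod)]2 and an electron-poor chiral biaryl bisphosphine, and the 2-aryl-substituted flavone enone is inert.
  - The fallback comes back to the route at 20, so step 14 is skipped.

**Step 14.**
- Hydride abstraction may compete at C2–H or at benzyl ether CH2 groups.
- Methanol may be lost to give a flav-3-ene.
- Fallback sets out from 19: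
  - Solvolysis of the C4 methyl ether (catalytic camphorsulfonic acid, THF/H2O, ionisation at C4 only) should give the (2R)-flavan-4-ol F5 as a C4 epimer mixture.
  - Dess–Martin periodinane with NaHCO3 in CH2Cl2 should oxidise it, coming back at 20.

**Step 10.**
- Oxidative addition into the electron-rich, doubly flanked triflate may be slow.
- Sulfur–oxygen hydrolysis of the triflate and protodeboronation of 12 may overtake the coupling.
- Fallback is transition-metal-free and sets out from 2 and 7:
  - Aldehyde 7 is converted with HC(OMe)3 and catalytic p-TsOH into the bromo dimethyl acetal F6.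
  - Bromine–lithium exchange (n-BuLi, THF, −78 °C) is followed by 1,2-addition to the C1 carbonyl of 2. This is the only carbonyl not deactivated as a doubly vinylogous ester. The product should be the p-quinol F7.
  - Zn in AcOH/THF/H2O reductively aromatises it and unmasks the aldehyde, giving the biaryl phenol aldehyde F8.
  - Claisen–Schmidt condensation with 9 should give the chalcone F9.
  - I2 (catalytic)/DMSO closes the flavone, coming back at 14.

**Further compounds**
F1 | step 13 | 2-(1-hydroxyethyl)-3,5-bis(benzyloxy)-4-arylphenol carrying the perbenzylated flavone (racemic carbinol) | CC(O)c1c(O)cc(OCc2ccccc2)c(-c2cc(OCc3ccccc3)c(OCc3ccccc3)cc2-c2cc(=O)c3c(OCc4ccccc4)cc(OCc4ccccc4)cc3o2)c1OCc1ccccc1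
F2 | step 13 | 2-hydroxy-4,6-bis(benzyloxy)-5-arylacetophenone carrying the perbenzylated flavone | CC(=O)c1c(O)cc(OCc2ccccc2)c(-c2cc(OCc3ccccc3)c(OCc3ccccc3)cc2-c2cc(=O)c3c(OCc4ccccc4)cc(OCc4ccccc4)cc3o2)c1OCc1ccccc1
F3 | step 13 | (E)-3-(dimethylamino)-1-arylprop-2-en-1-one from F2 | CN(C)/C=C/C(=O)c1c(O)cc(OCc2ccccc2)c(-c2cc(OCc3ccccc3)c(OCc3ccccc3)cc2-c2cc(=O)c3c(OCc4ccccc4)cc(OCc4ccccc4)cc3o2)c1OCc1ccccc1
F4 | step 13 | 5,7-bis(benzyloxy)-6-aryl-4H-chromen-4-one carrying the perbenzylated flavone | O=c1ccoc2cc(OCc3ccccc3)c(-c3cc(OCc4ccccc4)c(OCc4ccccc4)cc3-c3cc(=O)c4c(OCc5ccccc5)cc(OCc5ccccc5)cc4o3)c(OCc3ccccc3)c12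
F5 | step 14 | (2R)-flavan-4-ol heptabenzyl ether, C4 epimer mixture | OC1C[C@H](c2ccc(OCc3ccccc3)cc2)Oc2cc(OCc3ccccc3)c(-c3cc(OCc4ccccc4)c(OCc4ccccc4)cc3-c3cc(=O)c4c(OCc5ccccc5)cc(OCc5ccccc5)cc4o3)c(OCc3ccccc3)c21
F6 | step 10 | 2-bromo-4,5-bis(benzyloxy)benzaldehyde dimethyl acetal | COC(OC)c1cc(OCc2ccccc2)c(OCc2ccccc2)cc1Br
F7 | step 10 | 4-[4,5-bis(benzyloxy)-2-(dimethoxymethyl)phenyl]-3,5-bis(benzyloxy)-4-hydroxycyclohexa-2,5-dien-1-one | O=C1C=C(OCc2ccccc2)C(O)(c2cc(OCc3ccccc3)c(OCc3ccccc3)cc2C(OC)OC)C(OCc2ccccc2)=C1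
F8 | step 10 | 4,5-bis(benzyloxy)-2-[2,6-bis(benzyloxy)-4-hydroxyphenyl]benzaldehyde | O=Cc1cc(OCc2ccccc2)c(OCc2ccccc2)cc1-c1c(OCc2ccccc2)cc(O)cc1OCc1ccccc1
F9 | step 10 | (E)-2'-hydroxychalcone from F8 and 9 | O=C(/C=C/c1cc(OCc2ccccc2)c(OCc2ccccc2)cc1-c1c(OCc2ccccc2)cc(O)cc1OCc1ccccc1)c1c(O)cc(OCc2ccccc2)cc1OCc1ccccc1
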